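The target is read here as the fraction of starting material that has gone, for target and starting material at the last gamma reading sum to 98.7 % of the charge.

| setting | gamma | epsilon | theta | flask |
|---|---|---|---|---|
| starting material | 0.20 M | 0.20 M | 0.10 M | 0.20 M |
| gas phase | 93 mM (held) | 93 mM (held) | 93 mM (held) | 93 mM (held) |
| free catalyst | 0.67 mM | 1.5 mM | 1 mM | 1.0 mM |
| remark | run made earlier | run made earlier | run made earlier |  |
| time |  |  |  | 5.0 h |

- gamma (time / h: target / %, starting material / %): 0.667: 19.7, 80.7; 1.33: 34.8, 66.2; 2.00: 43.3, 56.4; 2.50: 48.9, 51.2; 3.00: 51.7, 47.0
- epsilon (time / h: target / %, starting material / %): 0.667: 20.4, 79.1; 1.33: 34.4, 64.7; 2.00: 45.1, 54.6; 2.50: 49.8, 48.9; 3.00: 53.6, 46.1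
- theta (time / h: target / %, starting material / %): 0.667: 27.6, 72.5; 1.33: 45.9, 55.1; 2.00: 54.7, 45.6; 2.50: 58.7, 41.4; 3.00: 62.7, 37.1

(scatter of a reading: 0.5 percentage points)

- at the start none of the gas is dissolved
- steps that have been proposed: 2 free catalyst -> spent catalyst B; target + free catalyst <-> isomer of the product + free catalyst; starting material + dissolved gas + free catalyst -> free catalyst + target; gas phase <-> dissolved gas; free catalyst -> spent catalyst A

- cedar: doubling the amount of free catalyst, all else as stated
- maple: doubling the transfer coefficient of the gas phase, all else as stated
- elm: doubling the saturation concentration of gas phase, all else as stated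

- the target standing at 5.0 h, as a percentage of the starting material charged
- concentration of dissolved gas in solution at 80 min, in percent of saturation
- the change that raises the amount of target at 5.0 h, in percent of the starting material charged most ("none" if none brings more than 2 percentage points) (cedar / maple / elm / none)
- amount of target at 5.0 h, in percent of the starting material charged, after cedar

So follow the fraction left, and hold two times against each other: the age of the run, and the lifetime of the starting material at that age, meaning the time in which it would vanish at its present fractional rate. Their ratio, read as the fall of ln(fraction left) per unit of ln(time) between the second and last readings, is the fade exponent: 0.421 in the gamma run, and 0.417 in the epsilon run, which holds 2.24 times the catalyst. With the ratio held fixed, the lifetime grows with age and the run fades.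

Carried from the last reading to 5.0 h, gamma leaves 0.379 and epsilon 0.373. The flask's catalyst lies between theirs, so I take 0.376 left and 0.624 as target. Going round once more, that small gap scaled to a doubling gives cedar 0.55 percentage points, less than the 2 points that counts, and about the size of the scatter.

The forecast stood higher on the target, with 64.5 %, 66 % of saturation, elm as best and 66.5 % after cedar, noting that “Rates fall much faster than starting material does”.

The flask gives 59.9 %, 45.3 % of saturation, elm as best and 60.9 % after cedar.

    2 free catalyst → spent catalyst B (k = 100 L mol⁻¹ min⁻¹)
    target + free catalyst ⇌ isomer of the product + free catalyst, rate k2*[free catalyst]*[target] forward; the back reaction follows from the equilibrium constant (K = 1.30, k = 2.90 L mol⁻¹ min⁻¹)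
    starting material + dissolved gas + free catalyst → free catalyst + target (k = 2600 L² mol⁻² min⁻¹)
    gas phase ⇌ dissolved gas, rate k4*(csat - [dissolved gas]) (kL = 0.0200 min⁻¹)
    free catalyst → spent catalyst A (k = 0.00800 min⁻¹)

Read again in this flask, the exponent is 0.359 between 2.50 h and 5.00 h, lower than the gamma reading taken over an earlier stretch, and my target stands 2.5 points high. Left ten times as long, the same flask shows an exponent of 0.0464, so at 5.0 h it has slowed but has not come to rest. Free catalyst stands at 0.382 % of its charge then and 0 % at 50.0 h. The long wait adds 3.9 points, bringing the target to 63.8 %, with 35.3 % of the starting material still unreacted.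

The numbers in the tables are simulated for substances that don't exist; the scatter is artificial.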